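## Analysis of the target

The target (34) is a longipinane sesquiterpenoid diester. Longipinane numbering is used throughout: C1 ketone, C2=C3 (C15 methyl on C3), cyclobutane C4–C5–C11–C10, C6 with the geminal methyls C12/C13, oxygenated C7 and C8, C9 methylene, C14 methyl on the quaternary C10. The cyclobutane is bridged across both diagonals: the enone bridge C1–C2–C3 joins C11 and C4 on one face (a bicyclo[3.1.1]hept-3-en-2-one), and the four-carbon bridge C6–C7–C8–C9 joins C5 and C10 on the other face (the seven-membered ring). Four of the six stereocentres sit on the cyclobutane (4R, 5S, 10R, 11R) and are locked to each other by the two bridges, with the C14 methyl and the C5 hydrogen on the face of the enone bridge. The other two are the trans-diol carbons (7S, 8S), esterified with the Z acid (angelate) at the neopentyl O7 and the E acid (tiglate) at O8. The seven-membered ring lies on a local mirror plane through C5, C10, C14 and C6–C9; only the remote difference between C11–C1(=O) and C4–C3 breaks it, so C7/C8 cannot be relayed from the core and need absolute control of their own. The angelate isomerises to the tiglate under base, nucleophilic catalysis or radical conditions; the pinane-type cyclobutane rearranges through cations and opens by retro-aldol whenever an oxygen on C5 is β to a C1 carbonyl. The feature that invites the key step is the ring C11–C1–C2–C3–C4 closed across the cyclobutane: C10/C11 read as a trisubstituted alkene (C10 carries methyl and chain) and C5/C4 as a ketene, joined by the three-atom tether C1–C2–C3.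

## Retrosynthetic reasoning

34 back to 26. The enone is not carried through the route. It is unmasked last from a C1 silyl ether and an exocyclic C3=C15 alkene (32, via 33), both of which come directly from the key step. The two esters go on before that (31 from 28 and 29; 28 from 26 and 27), the less hindered O8 first, the angelate after every basic or radical step.

26 back to 23. Because of the local mirror plane, C8 has to be set by a reagent, and this is done on the class of alkene where chiral dioxirane catalysts are most dependable: the cyclic trisubstituted enol ether 23. Epoxidation and hydrolysis give the α-hydroxy ketone 25; C7 is then relayed from C8 by hydroxyl-directed hydride delivery, which gives the trans-diol 26.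

23 back to 20. The C5 hydrogen replaces a tertiary hydroxyl (20, through xanthate 22). Inside the tricycle the C5 radical can only accept hydrogen on the face the oxygen left, so the configuration is not at risk.

20 back to 15. Two bonds are cut: C7=C8 by ring-closing metathesis of the allyl group and the methyl enol ether in 19, and C5–C6 by addition of the enolate 17 of methyl isobutyrate 16 to a cyclobutanone. C5–C6 joins two fully substituted carbons; carbonyl addition is the one dependable way to make it, and the ketone of 15 offers exactly that. The ester carbon becomes C7 (19 from 18).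

15 back to 12 (key disconnection). Both C5–C11 and C4–C10 are cut: the cyclobutanone is the [2+2] adduct of a vinylketene (14) and the C10=C11 alkene of an acyclic trienoic acid (12). This removes two rings and three stereocentres at once. The forward step must pick the bridged over the fused mode and one alkene face; the allylic C1 silyl ether is there to do the latter.

12 back to 1, 6. The acid 12 comes from ester 10, made by a catalytic asymmetric vinylogous aldol reaction of enal 5 with dienolate 8 (from 6), which sets the one catalytic stereocentre of the core. Enal 5 comes from pent-1-en-4-yne 1 by carboalumination, which fixes the E geometry that later places C14 syn to the enone bridge.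

## Alternatives that were turned down

Alternative 1: The textbook route makes one cyclobutane bond (C4–C10) last. A cis-fused bicyclo[5.4.0]undecane of the himachalane type (from an enone–alkene photocycloaddition and ring expansion), carrying a C9 ketone and a C4 sulfonate (A1), would close the four-membered ring by intramolecular enolate alkylation (4-exo-tet). It was turned down for these reasons:
- C10 must be acidified by a C9 carbonyl the target lacks; removing it next to the oxygenated C8 costs several steps.
- The most strained bond is made last under strongly basic conditions, where elimination of the allylic sulfonate and O-alkylation compete.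
- A1 with its stereocentres takes about as many steps as the whole proposed route to the tricycle.
- The C7/C8 diol would still need independent control.

Alternative 2: A transannular crossed [2+2] photocycloaddition of the humulene-type cycloundecatrienone A2 would form C5–C11 and C4–C10 in one step from an eleven-membered ring. It was turned down for these reasons:
- C10=C11 and C4=C5 are a 1,6-diene through C1–C3, so first bonding should give the five-membered ring (C11–C4) and the fused, not the bridged, adduct.
- A cross-conjugated trienone dissipates excitation by E/Z isomerisation.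
- Nothing in A2 pairs the alkene faces with the diol configuration.
- An enantiopure A2 costs as much as the route itself.

Alternative 3: Skeleton first: take the hydrocarbon α-longipinene A3, oxidise the allylic position to the enone A4, then hydroxylate C7 and C8 by C–H oxidation. It was turned down for these reasons:
- C7, C8 and C9 are three similar unactivated methylenes, remote from the enone on the opposite face of the cyclobutane, and no directing group reaches them.
- Intrinsic reactivity would favour C8 or C9 over the neopentyl C7.
- Two oxygenations with a trans relationship would face the same local mirror plane with no handle at all.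
- The route would depend on the availability of the right enantiomer of A3.

Key step: step 7

Assumption: the ester on the oxygen next to the gem-dimethyl carbon is read from the SMILES as the Z (angelate) and the other as the E (tiglate) 2-methylbut-2-enoate, and both enantiomers of the chiral catalysts of steps 4 and 13 are taken as obtainable.

## Route

Step 1
Reactants: 1 pent-1-en-4-yne
Product: 4 (E)-3-methylhexa-2,5-dien-1-ol, via alkenylalane 2 (not isolated), via lithium alanate 3 (not isolated)
Conditions: Me3Al, Cp2ZrCl2 (0.25 equiv), CH2Cl2, 0 °C to rt; n-BuLi, THF, −30 °C; (CH2O)n, rt; aq. HCl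
Reagents that add atoms: trimethylaluminium, C[Al](C)C; formaldehyde (from paraformaldehyde), C=O
Why: Negishi carboalumination adds methyl and aluminium syn across the terminal alkyne, so the allyl group ends trans to the metal; the alanate is hydroxymethylated with retention to give the E allylic alcohol, and the isolated alkene is left alone.

Step 2
Reactants: 4 (E)-3-methylhexa-2,5-dien-1-ol
Product: 5 (E)-3-methylhexa-2,5-dienal
Conditions: MnO2 (excess), CH2Cl2, rt
Reagents that add atoms: none
Why: MnO2 oxidises allylic alcohols to enals under neutral conditions, so the skipped diene should neither isomerise into conjugation nor lose its E geometry.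

Step 3
Reactants: 6 methyl 3-methylbut-2-enoate
Product: 8 tert-butyl[(1-methoxy-3-methylbuta-1,3-dien-1-yl)oxy]dimethylsilane, via lithium dienolate 7 (not isolated)
Conditions: LiN(iPr)2, THF, −78 °C; TBSCl, DMPU, −78 °C to rt
Reagents that add atoms: tert-butylchlorodimethylsilane, CC(C)(C)[Si](C)(C)Cl
Why: γ-Deprotonation of the senecioate gives the cross-conjugated dienolate, which is silylated on oxygen (silyl ketene acetal formation); the ketene acetal geometry is immaterial.

Step 4
Reactants: 5 (E)-3-methylhexa-2,5-dienal; 8 silyl dienol ether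
Product: 10 methyl (2E,5S,6E)-5-hydroxy-3,7-dimethyldeca-2,6,9-trienoate, via trichlorosilyl aldolate 9 (not isolated)
Conditions: SiCl4 (1.1 equiv), (S,S)-bisphosphoramide Lewis base (binaphthyl-2,2′-diamine-derived, pentamethylene-linked; 5 mol%), iPr2NEt (cat.), CH2Cl2, −78 °C; aq. KF/NaHCO3
Reagents that add atoms: none
Why: Vinylogous Mukaiyama aldol with a Lewis-base-activated silicon Lewis acid: the dienolate reacts at its γ-carbon to give the E enoate, and the catalyst is chosen to direct Si-face attack on the enal, which gives 5S (the future C1); this is the one catalytic stereocentre from which the core is relayed.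

Step 5
Reactants: 10 methyl (2E,5S,6E)-5-hydroxy-3,7-dimethyldeca-2,6,9-trienoate
Product: 11 methyl (2E,5S,6E)-5-[(tert-butyldimethylsilyl)oxy]-3,7-dimethyldeca-2,6,9-trienoate
Conditions: TBSCl, imidazole, DMF, rt
Reagents that add atoms: tert-butylchlorodimethylsilane, CC(C)(C)[Si](C)(C)Cl
Why: Standard silylation of a secondary allylic alcohol; the bulky ether protects O1 and later serves as the stereocontrol element of the key step.

Step 6
Reactants: 11 silyl ether ester
Product: 12 (2E,5S,6E)-5-[(tert-butyldimethylsilyl)oxy]-3,7-dimethyldeca-2,6,9-trienoic acid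
Conditions: LiOH, THF/MeOH/H2O, 0 °C to rt; aq. HCl to pH 4
Reagents that add atoms: lithium hydroxide, [Li+].[OH-]
Why: Saponification at low temperature; mild conditions are chosen so that vinylogous β-elimination of the silyloxy group does not compete.

Step 7
Reactants: 12 (2E,5S,6E)-5-[(tert-butyldimethylsilyl)oxy]-3,7-dimethyldeca-2,6,9-trienoic acid
Product: 15 (1R,2S,5R,7R)-2-[(tert-butyldimethylsilyl)oxy]-7-methyl-4-methylidene-7-(prop-2-en-1-yl)bicyclo[3.1.1]heptan-6-one, via acid chloride 13 (not isolated), via vinylketene 14 (not isolated)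
Conditions: 1-chloro-N,N,2-trimethylprop-1-en-1-amine, CH2Cl2, 0 °C to rt; slow addition to Et3N (3 equiv), toluene, 110 °C, high dilution
Reagents that add atoms: none
Why: Acid chloride 13 loses HCl by 1,4-elimination (Et3N takes a proton from the C15 methyl, which is cis to the acyl group in the 2E acid) to give vinylketene 14, which adds across the trisubstituted C10=C11 alkene in a concerted, asynchronous [2+2] cycloaddition that is suprafacial on the alkene; the closest known reaction type is the intramolecular vinylketene–alkene cycloaddition of geranyl- and farnesyl-type dienoyl chlorides to 2-methylidenebicyclo[3.1.1]heptan-6-ones. The electrophilic ketene carbon C5 bonds to the less substituted alkene carbon C11 and closes the six-membered ring (C11–C1–C2–C3–C4–C5) through the three-atom tether, while positive charge builds at the trisubstituted C10, which then bonds to the ketene α-carbon C4 and closes the cyclobutanone; this polarisation enforces the bridged mode over the fused bicyclo[3.2.0] mode. C10 is set by the 6E geometry: the C14 methyl is cis to the tether and ends syn to the C1–C3 bridge, the allyl group anti. C11 and C4 follow from C10 because the bicycle can only close cis. The alkene face is chosen by the allylic C1 stereocentre: to avoid A(1,3) strain with the cis C14 methyl the C1–H eclipses the alkene, the ketene chain attacks from one face and the silyloxy group sits on the other, so it ends anti to the methyl-bearing bridge, where it also avoids a 1,3-clash with C14 in the product. The step needs deprotonation at the methyl and not at C2 (the C2 pathway is unproductive), reaction at the trisubstituted alkene and not the remote vinyl group (only the former is within reach and nucleophilic enough), and high dilution against ketene dimerisation.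

Step 8
Reactants: 15 bicyclic cyclobutanone; 16 methyl 2-methylpropanoate
Product: 18 methyl 2-[(2S)-2-[(tert-butyldimethylsilyl)oxy]-6-hydroxy-7-methyl-4-methylidene-7-(prop-2-en-1-yl)bicyclo[3.1.1]heptan-6-yl]-2-methylpropanoate (ring configuration as in 15; 6-OH syn to the C2–C4 bridge), via lithium enolate 17 (not isolated)
Conditions: 16, LiN(iPr)2, THF, −78 °C; then 15, −78 °C; aq. NH4Cl
Reagents that add atoms: none
Why: Ester enolate aldol addition to a strained, non-enolisable cyclobutanone forms the hindered C5–C6 bond; the face toward the three-carbon bridge is blocked, so the nucleophile should enter anti to it, on the side that carries the allyl group, and the adduct does not revert because that would restore cyclobutanone strain.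

Step 9
Reactants: 18 β-hydroxy ester
Product: 19 (2S)-2-[(tert-butyldimethylsilyl)oxy]-6-(3-methoxy-2-methylbut-3-en-2-yl)-7-methyl-4-methylidene-7-(prop-2-en-1-yl)bicyclo[3.1.1]heptan-6-ol (ring configuration as in 18)
Conditions: Cp2TiMe2 (3 equiv), toluene/THF, 70 °C, dark
Reagents that add atoms: dimethyltitanocene, [CH3-].[CH3-].[Ti+4].c1cc[cH-]c1.c1cc[cH-]c1
Why: Petasis methylenation turns even α-quaternary esters into methyl enol ethers under non-acidic conditions; the free tertiary hydroxyl is carried as its titanium alkoxide and returns on work-up.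

Step 10
Reactants: 19 acyclic methyl enol ether
Product: 20 (1S)-1-[(tert-butyldimethylsilyl)oxy]-7-methoxylongipina-3(15),7-dien-5-ol (5-OH syn to the C1–C3 bridge; C4/C10/C11 as in 34)
Conditions: second-generation Grubbs catalyst RuCl2(H2IMes)(PCy3)(=CHPh) (10 mol%), toluene, 80 °C, argon sparge
Reagents that add atoms: none
Why: Ring-closing metathesis between the allyl group and the 2-methoxyalkene, held cis-1,3 on the cyclobutane, closes the seven-membered ring as a cyclic enol ether with loss of ethene; the catalyst loads on the unhindered allyl terminus.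

Step 11
Reactants: 20 tricyclic tertiary alcohol
Product: 22 O-[(1S)-1-[(tert-butyldimethylsilyl)oxy]-7-methoxylongipina-3(15),7-dien-5-yl] S-methyl dithiocarbonate, via potassium xanthate 21 (not isolated)
Conditions: KN(SiMe3)2, THF, −78 to 0 °C; CS2; MeI
Reagents that add atoms: carbon disulfide, S=C=S; iodomethane, CI
Why: Xanthate formation from the tertiary alkoxide; this tertiary xanthate cannot undergo Chugaev elimination because its only β-hydrogens are at bridgeheads and C6 is quaternary.

Step 12
Reactants: 22 xanthate
Product: 23 (1S)-1-[(tert-butyldimethylsilyl)oxy]-7-methoxylongipina-3(15),7-diene (C4/C5/C10/C11 as in 34)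
Conditions: Bu3SnH, AIBN (cat.), toluene, 110 °C
Reagents that add atoms: none
Why: Barton–McCombie deoxygenation; the C5 radical is held in the tricycle and can take hydrogen only on the face the oxygen left, so C5–H forms with retention (5S of the target), and the neighbouring enol ether π-system is orthogonal to the radical orbital, so no vinyl shift is expected.

Step 13
Reactants: 23 tricyclic methyl enol ether
Product: 25 (1S,8S)-1-[(tert-butyldimethylsilyl)oxy]-8-hydroxylongipin-3(15)-en-7-one, via methoxy epoxide 24 (not isolated)
Conditions: 1,2:4,5-di-O-isopropylidene-β-L-erythro-2,3-hexodiulo-2,6-pyranose (30 mol%), KHSO5 (as 2KHSO5·KHSO4·K2SO4, 1.2 equiv), K2CO3, Bu4NHSO4, MeCN/dimethoxymethane/aq. buffer pH 10.5, −10 to 0 °C; then wet silica gel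
Reagents that add atoms: potassium peroxymonosulfate, [K+].[O-]S(=O)(=O)OO; water, O
Why: Shi epoxidation of an electron-rich cyclic trisubstituted enol ether, which should react well before the hindered exocyclic alkene; because the seven-membered ring is locally mirror-symmetric the face is chosen by the catalyst, and the L-fructose-derived ketone is picked by analogy with 1-substituted cycloalkenes to put oxygen on the face that gives 8S. The 2-methoxyoxirane opens at the acetal carbon on work-up, so the C8–O bond is kept.

Step 14
Reactants: 25 α-hydroxy ketone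
Product: 26 (1S,7S,8S)-1-[(tert-butyldimethylsilyl)oxy]longipin-3(15)-ene-7,8-diol
Conditions: Me4NBH(OAc)3, MeCN/AcOH, −30 to 0 °C
Reagents that add atoms: none
Why: Hydroxyl-directed triacetoxyborohydride reduction: the hydride is delivered intramolecularly from boron bound to O8 to the face of the C7 carbonyl on which O8 lies, so the new hydroxyl ends trans (7S); this is a 1,2-relay from the reagent-set C8.

Step 15
Reactants: 26 trans-diol; 27 (E)-2-methylbut-2-enoyl chloride
Product: 28 (1S,7S,8S)-1-[(tert-butyldimethylsilyl)oxy]-7-hydroxylongipin-3(15)-en-8-yl (E)-2-methylbut-2-enoate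
Conditions: 27 (1.1 equiv), pyridine, DMAP (cat.), CH2Cl2, −20 to 0 °C
Reagents that add atoms: none
Why: Acylation under nucleophilic catalysis should pick the C8 hydroxyl, which is flanked by a methylene, over the neopentyl C7 hydroxyl next to the gem-dimethyl carbon.

Step 16
Reactants: 28 hydroxy tiglate; 29 (Z)-2-methylbut-2-enoic acid
Product: 31 (1S,7S,8S)-1-[(tert-butyldimethylsilyl)oxy]-8-[(E)-2-methylbut-2-enoyloxy]longipin-3(15)-en-7-yl (Z)-2-methylbut-2-enoate, via mixed anhydride 30 (not isolated)
Conditions: 29, 2,4,6-trichlorobenzoyl chloride, Et3N, toluene, rt; then 28, toluene, 80 °C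
Reagents that add atoms: none
Why: Yamaguchi-type mixed-anhydride esterification run without a nucleophilic catalyst or strong base, the conditions known to keep the Z geometry of angelates; heat is needed for the neopentyl alcohol.

Step 17
Reactants: 31 diester silyl ether
Product: 32 (1S,7S,8S)-1-hydroxy-8-[(E)-2-methylbut-2-enoyloxy]longipin-3(15)-en-7-yl (Z)-2-methylbut-2-enoate
Conditions: HF·pyridine, pyridine/THF, 0 °C to rt
Reagents that add atoms: none
Why: Buffered fluoride desilylation; neither ester nor the exocyclic alkene is affected, and no base is present that could move acyl groups or isomerise the angelate.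

Step 18
Reactants: 32 diester alcohol
Product: 34 (4R,5S,7S,8S,10R,11R)-7-[(Z)-2-methylbut-2-enoyloxy]-8-[(E)-2-methylbut-2-enoyloxy]longipin-2-en-1-one, via unconjugated ketone 33 (not isolated)
Conditions: Dess–Martin periodinane, NaHCO3, CH2Cl2, rt; then Et3N, CH2Cl2, rt
Reagents that add atoms: none
Why: Dess–Martin oxidation gives the β,γ-unsaturated ketone; C2 is the only enolisable position (C11 is a bridgehead), so mild amine base moves the exocyclic double bond into conjugation and gives the enone, the C1 stereocentre having done its work.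

## Compound list

1 | pent-1-en-4-yne | C#CCC=C | starting material
2 | (E)-dimethyl(2-methylpenta-1,4-dien-1-yl)alane | C=CC/C(C)=C/[Al](C)C | intermediate
3 | lithium butyl(dimethyl)[(E)-2-methylpenta-1,4-dien-1-yl]alanate | [Li+].C=CC/C(C)=C/[Al-](C)(C)CCCC | intermediate
4 | (E)-3-methylhexa-2,5-dien-1-ol | C=CC/C(C)=C/CO | intermediate
5 | (E)-3-methylhexa-2,5-dienal | C=CC/C(C)=C/C=O | intermediate
6 | methyl 3-methylbut-2-enoate | COC(=O)C=C(C)C | starting material
7 | lithium 1-methoxy-3-methylbuta-1,3-dien-1-olate | [Li+].COC([O-])=CC(C)=C | intermediate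
8 | tert-butyl[(1-methoxy-3-methylbuta-1,3-dien-1-yl)oxy]dimethylsilane (ketene acetal geometry not defined) | COC(O[Si](C)(C)C(C)(C)C)=CC(C)=C | intermediate
9 | methyl (2E,5S,6E)-3,7-dimethyl-5-[(trichlorosilyl)oxy]deca-2,6,9-trienoate | COC(=O)/C=C(\C)C[C@H](O[Si](Cl)(Cl)Cl)/C=C(\C)CC=C | intermediate
10 | methyl (2E,5S,6E)-5-hydroxy-3,7-dimethyldeca-2,6,9-trienoate | COC(=O)/C=C(\C)C[C@H](O)/C=C(\C)CC=C | intermediate
11 | methyl (2E,5S,6E)-5-[(tert-butyldimethylsilyl)oxy]-3,7-dimethyldeca-2,6,9-trienoate | COC(=O)/C=C(\C)C[C@H](O[Si](C)(C)C(C)(C)C)/C=C(\C)CC=C | intermediate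
12 | (2E,5S,6E)-5-[(tert-butyldimethylsilyl)oxy]-3,7-dimethyldeca-2,6,9-trienoic acid | OC(=O)/C=C(\C)C[C@H](O[Si](C)(C)C(C)(C)C)/C=C(\C)CC=C | intermediate
13 | (2E,5S,6E)-5-[(tert-butyldimethylsilyl)oxy]-3,7-dimethyldeca-2,6,9-trienoyl chloride | ClC(=O)/C=C(\C)C[C@H](O[Si](C)(C)C(C)(C)C)/C=C(\C)CC=C | intermediate
14 | (5S,6E)-5-[(tert-butyldimethylsilyl)oxy]-7-methyl-3-methylidenedeca-1,6,9-trien-1-one (vinylketene) | O=C=CC(=C)C[C@H](O[Si](C)(C)C(C)(C)C)/C=C(\C)CC=C | intermediate
15 | (1R,2S,5R,7R)-2-[(tert-butyldimethylsilyl)oxy]-7-methyl-4-methylidene-7-(prop-2-en-1-yl)bicyclo[3.1.1]heptan-6-one | C=CC[C@@]2(C)[C@@H]3[C@@H](O[Si](C)(C)C(C)(C)C)CC(=C)[C@H]2C3=O | intermediate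
16 | methyl 2-methylpropanoate | COC(=O)C(C)C | starting material
17 | lithium 1-methoxy-2-methylprop-1-en-1-olate | [Li+].COC([O-])=C(C)C | intermediate
18 | methyl 2-[(2S)-2-[(tert-butyldimethylsilyl)oxy]-6-hydroxy-7-methyl-4-methylidene-7-(prop-2-en-1-yl)bicyclo[3.1.1]heptan-6-yl]-2-methylpropanoate (6-OH syn to the C2–C4 bridge) | C=CC[C@@]2(C)[C@@H]3[C@@H](O[Si](C)(C)C(C)(C)C)CC(=C)[C@H]2[C@]3(O)C(C)(C)C(=O)OC | intermediate
19 | (2S)-2-[(tert-butyldimethylsilyl)oxy]-6-(3-methoxy-2-methylbut-3-en-2-yl)-7-methyl-4-methylidene-7-(prop-2-en-1-yl)bicyclo[3.1.1]heptan-6-ol | C=CC[C@@]2(C)[C@@H]3[C@@H](O[Si](C)(C)C(C)(C)C)CC(=C)[C@H]2[C@]3(O)C(C)(C)C(=C)OC | intermediate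
20 | (1S)-1-[(tert-butyldimethylsilyl)oxy]-7-methoxylongipina-3(15),7-dien-5-ol (5-OH syn to the C1–C3 bridge) | COC1=CC[C@@]2(C)[C@@H]3[C@@H](O[Si](C)(C)C(C)(C)C)CC(=C)[C@H]2[C@]3(O)C1(C)C | intermediate
21 | potassium O-[(1S)-1-[(tert-butyldimethylsilyl)oxy]-7-methoxylongipina-3(15),7-dien-5-yl] dithiocarbonate | [K+].COC1=CC[C@@]2(C)[C@@H]3[C@@H](O[Si](C)(C)C(C)(C)C)CC(=C)[C@H]2[C@]3(OC(=S)[S-])C1(C)C | intermediate
22 | O-[(1S)-1-[(tert-butyldimethylsilyl)oxy]-7-methoxylongipina-3(15),7-dien-5-yl] S-methyl dithiocarbonate | COC1=CC[C@@]2(C)[C@@H]3[C@@H](O[Si](C)(C)C(C)(C)C)CC(=C)[C@H]2[C@]3(OC(=S)SC)C1(C)C | intermediate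
23 | (1S)-1-[(tert-butyldimethylsilyl)oxy]-7-methoxylongipina-3(15),7-diene | COC1=CC[C@@]2(C)[C@@H]3[C@@H](O[Si](C)(C)C(C)(C)C)CC(=C)[C@H]2[C@@H]3C1(C)C | intermediate
24 | (1S,8S)-1-[(tert-butyldimethylsilyl)oxy]-7,8-epoxy-7-methoxylongipin-3(15)-ene (epoxide on the face of C8 turned toward C11) | CO[C@@]15O[C@H]5C[C@@]2(C)[C@@H]3[C@@H](O[Si](C)(C)C(C)(C)C)CC(=C)[C@H]2[C@@H]3C1(C)C | intermediate
25 | (1S,8S)-1-[(tert-butyldimethylsilyl)oxy]-8-hydroxylongipin-3(15)-en-7-one | O=C1[C@@H](O)C[C@@]2(C)[C@@H]3[C@@H](O[Si](C)(C)C(C)(C)C)CC(=C)[C@H]2[C@@H]3C1(C)C | intermediate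
26 | (1S,7S,8S)-1-[(tert-butyldimethylsilyl)oxy]longipin-3(15)-ene-7,8-diol | O[C@@H]1[C@@H](O)C[C@@]2(C)[C@@H]3[C@@H](O[Si](C)(C)C(C)(C)C)CC(=C)[C@H]2[C@@H]3C1(C)C | intermediate
27 | (E)-2-methylbut-2-enoyl chloride (tigloyl chloride) | C/C=C(\C)C(Cl)=O | starting material
28 | (1S,7S,8S)-1-[(tert-butyldimethylsilyl)oxy]-7-hydroxylongipin-3(15)-en-8-yl (E)-2-methylbut-2-enoate | O[C@@H]1[C@@H](OC(=O)/C(C)=C/C)C[C@@]2(C)[C@@H]3[C@@H](O[Si](C)(C)C(C)(C)C)CC(=C)[C@H]2[C@@H]3C1(C)C | intermediate
29 | (Z)-2-methylbut-2-enoic acid (angelic acid) | C/C=C(/C)C(=O)O | starting material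
30 | (Z)-2-methylbut-2-enoic 2,4,6-trichlorobenzoic anhydride | C/C=C(/C)C(=O)OC(=O)c1c(Cl)cc(Cl)cc1Cl | intermediate
31 | (1S,7S,8S)-1-[(tert-butyldimethylsilyl)oxy]-8-[(E)-2-methylbut-2-enoyloxy]longipin-3(15)-en-7-yl (Z)-2-methylbut-2-enoate | C/C=C(/C)C(=O)O[C@@H]1[C@@H](OC(=O)/C(C)=C/C)C[C@@]2(C)[C@@H]3[C@@H](O[Si](C)(C)C(C)(C)C)CC(=C)[C@H]2[C@@H]3C1(C)C | intermediate
32 | (1S,7S,8S)-1-hydroxy-8-[(E)-2-methylbut-2-enoyloxy]longipin-3(15)-en-7-yl (Z)-2-methylbut-2-enoate | C/C=C(/C)C(=O)O[C@@H]1[C@@H](OC(=O)/C(C)=C/C)C[C@@]2(C)[C@@H]3[C@@H](O)CC(=C)[C@H]2[C@@H]3C1(C)C | intermediate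
33 | (7S,8S)-8-[(E)-2-methylbut-2-enoyloxy]-1-oxolongipin-3(15)-en-7-yl (Z)-2-methylbut-2-enoate | C/C=C(/C)C(=O)O[C@@H]1[C@@H](OC(=O)/C(C)=C/C)C[C@@]2(C)[C@@H]3C(=O)CC(=C)[C@H]2[C@@H]3C1(C)C | intermediate
34 | (4R,5S,7S,8S,10R,11R)-7-[(Z)-2-methylbut-2-enoyloxy]-8-[(E)-2-methylbut-2-enoyloxy]longipin-2-en-1-one (CNP0355097.1) | C/C=C(/C)C(=O)O[C@@H]1[C@@H](OC(=O)/C(C)=C/C)C[C@@]2(C)[C@@H]3C(=O)C=C(C)[C@H]2[C@@H]3C1(C)C | target

## Step count and least certain steps

Total step count: 18. Longest linear sequence: 17 steps (1 to 34 through steps 1, 2 and 4–18; step 3 prepares the dienolate 8 on a side branch).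

Step 7 (key step). Three processes could go wrong: loss of the silyloxy group by vinylogous elimination or deprotonation at C2 instead of C15 under hot amine base; ketene dimerisation; and incomplete facial control by the C1 ether. The fallback replaces the base-generated ketene by a cationic keteniminium ion, formed without amine at reflux. It sets out from 12: 13 is treated with pyrrolidine to give the pyrrolidine amide F1; triflic anhydride and 2,4,6-collidine in 1,2-dichloroethane give the vinylketeniminium triflate F2; this should cyclise in the same bridged sense to the cyclobutaniminium triflate F3, and aqueous NaHCO3 hydrolysis returns to the route at 15.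

Step 10. The ruthenium carbene may be trapped unproductively on the enol ether, and closure at a 1,1-disubstituted alkene next to a quaternary carbon may be slow. The fallback closes the same C7=C8 bond by carbonyl olefination instead of alkene metathesis. It sets out from 18: a titanium ethylidene reagent (TiCl4, Zn, PbCl2 cat., TMEDA, CH3CHBr2, THF) should exchange with the allyl group and olefinate the ester intramolecularly, returning at 20 without any new isolated compound.

Step 11. The hindered tertiary alkoxide may add slowly to CS2, and the silyl group may migrate from O1 to the neighbouring alkoxide so that the wrong oxygen is derivatised. The fallback avoids the alkoxide. It sets out from 20: acylation of the neutral alcohol with methyl chlorooxoacetate, pyridine and DMAP gives the methyl oxalate F4, and Bu3SnH/AIBN reduction of this tertiary oxalate returns at 23.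

Step 13. Facial discrimination may be lower than in the model cycloalkenes because of the gem-dimethyl neighbour, the exocyclic C3=C15 alkene may be epoxidised in competition, and the α-hydroxy ketone may undergo α-ketol rearrangement. The fallback transfers oxygen to an enolate from a chiral oxaziridine. It sets out from 23: mild aqueous acid gives the C7 ketone F5; KN(SiMe3)2 gives the potassium enolate F6, which can only form toward C8; hydroxylation with the appropriate enantiomer of (camphorsulfonyl)oxaziridine returns at 25.

Step 16. The forced acylation of the neopentyl alcohol may isomerise the Z ester to the E ester, and the tiglate may migrate before acylation. The fallback builds the Z double bond on the molecule. It sets out from 28: carbodiimide esterification with 2-[bis(2,2,2-trifluoroethoxy)phosphoryl]propanoic acid gives the phosphonate ester F7, and Still–Gennari olefination with acetaldehyde (KN(SiMe3)2, 18-crown-6, THF, −78 °C) returns at 31.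

## Further compounds

F1 | step 7 | 1-[(2E,5S,6E)-5-[(tert-butyldimethylsilyl)oxy]-3,7-dimethyldeca-2,6,9-trienoyl]pyrrolidine | O=C(/C=C(\C)C[C@H](O[Si](C)(C)C(C)(C)C)/C=C(\C)CC=C)N1CCCC1
F2 | step 7 | 1-[(5S,6E)-5-[(tert-butyldimethylsilyl)oxy]-7-methyl-3-methylidenedeca-1,6,9-trien-1-ylidene]pyrrolidinium trifluoromethanesulfonate | C=C(C=C=[N+]1CCCC1)C[C@H](O[Si](C)(C)C(C)(C)C)/C=C(\C)CC=C.[O-]S(=O)(=O)C(F)(F)F
F3 | step 7 | 1-[(2S)-2-[(tert-butyldimethylsilyl)oxy]-7-methyl-4-methylidene-7-(prop-2-en-1-yl)bicyclo[3.1.1]heptan-6-ylidene]pyrrolidinium trifluoromethanesulfonate (ring configuration as in 15) | C=CC[C@@]2(C)[C@@H]3[C@@H](O[Si](C)(C)C(C)(C)C)CC(=C)[C@H]2C3=[N+]4CCCC4.[O-]S(=O)(=O)C(F)(F)F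
F0 | step 10 | none | none
F4 | step 11 | (1S)-1-[(tert-butyldimethylsilyl)oxy]-7-methoxylongipina-3(15),7-dien-5-yl methyl oxalate | COC1=CC[C@@]2(C)[C@@H]3[C@@H](O[Si](C)(C)C(C)(C)C)CC(=C)[C@H]2[C@]3(OC(=O)C(=O)OC)C1(C)C
F5 | step 13 | (1S)-1-[(tert-butyldimethylsilyl)oxy]longipin-3(15)-en-7-one | O=C1CC[C@@]2(C)[C@@H]3[C@@H](O[Si](C)(C)C(C)(C)C)CC(=C)[C@H]2[C@@H]3C1(C)C
F6 | step 13 | potassium (1S)-1-[(tert-butyldimethylsilyl)oxy]longipina-3(15),7-dien-7-olate | [K+].[O-]C1=CC[C@@]2(C)[C@@H]3[C@@H](O[Si](C)(C)C(C)(C)C)CC(=C)[C@H]2[C@@H]3C1(C)C
F7 | step 16 | (1S,7S,8S)-1-[(tert-butyldimethylsilyl)oxy]-8-[(E)-2-methylbut-2-enoyloxy]longipin-3(15)-en-7-yl 2-[bis(2,2,2-trifluoroethoxy)phosphoryl]propanoate (phosphonate α-carbon not defined) | CC(P(=O)(OCC(F)(F)F)OCC(F)(F)F)C(=O)O[C@@H]1[C@@H](OC(=O)/C(C)=C/C)C[C@@]2(C)[C@@H]3[C@@H](O[Si](C)(C)C(C)(C)C)CC(=C)[C@H]2[C@@H]3C1(C)C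
A1 | alternative 1 | cis-fused 4-(methanesulfonyloxy)-3,6,6,10-tetramethylbicyclo[5.4.0]undec-2-ene-1,9-dione, numbered as the target with the C4–C10 bond missing (C10 configuration not defined) | CC1C(=O)CCC(C)(C)[C@@H]2[C@H]1C(=O)C=C(C)[C@H]2OS(C)(=O)=O
A2 | alternative 2 | (2E,4E,7S,8S,10E)-7,8-dihydroxy-3,6,6,10-tetramethylcycloundeca-2,4,10-trien-1-one | O[C@@H]1[C@@H](O)C/C(C)=C/C(=O)/C=C(C)/C=C/C1(C)C
A3 | alternative 3 | α-longipinene (longipin-2-ene) with the ring configuration of 34 | C1CC[C@@]2(C)[C@@H]3CC=C(C)[C@H]2[C@@H]3C1(C)C
A4 | alternative 3 | longipin-2-en-1-one with the ring configuration of 34 | C1CC[C@@]2(C)[C@@H]3C(=O)C=C(C)[C@H]2[C@@H]3C1(C)C
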